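**Retrosynthetic overview**
- The target comes from TES removal of its 6-O-silyl ether. The only ring, the cyclohexa-1,3-diene, is closed in the penultimate step by ring-closing metathesis of an acyclic 1,5,7-triene (forms C3=C4).
- The triene dibenzoate comes from a DCC coupling of a C9 silyl-protected triene-diol with two benzoic acid units.
- The C9 unit comes from chelation-controlled addition of a C5 (Z)-alkenylmagnesium (from but-2-yne-1,4-diol) to a C4 (R)-α-PMB-oxy aldehyde (from 2-vinyloxirane). The resolution sets C5 and the addition sets C6.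
- Ring order: one carbocycle, formed after both fragment couplings.

Assumption: racemic 2-vinyloxirane, but-2-yne-1,4-diol and benzaldehyde are the purchased starting materials; the benzoyl groups are brought in as benzoic acid made from benzaldehyde, and PMB and TES serve only as protecting groups.

**Route**

Step 1
Reactants: 1 but-2-yne-1,4-diol (3 equiv)
Product: 2 4-[(4-methoxybenzyl)oxy]but-2-yn-1-ol
Conditions: PMBCl (1 equiv), powdered KOH, DMSO, rt
Reagents that add atoms: 4-methoxybenzyl chloride, COc1ccc(CCl)cc1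
Why: Williamson etherification; the excess of the symmetrical diol favours mono-alkylation.

Step 2
Reactants: 2 4-[(4-methoxybenzyl)oxy]but-2-yn-1-ol
Product: 4 (2Z)-3-iodo-4-[(4-methoxybenzyl)oxy]but-2-en-1-ol, via cyclic alkenylalanate 3 (not isolated)
Conditions: Red-Al, THF, 0 °C to rt; then I2, THF, −78 to 0 °C
Reagents that add atoms: iodine, II
Why: Hydroxyl-directed trans-hydroalumination puts aluminium on the distal alkyne carbon in a five-membered alanate, and iodinolysis with retention fixes the Z geometry (iodine cis to the CH2OH carbon).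

Step 3
Reactants: 4 (2Z)-3-iodo-4-[(4-methoxybenzyl)oxy]but-2-en-1-ol
Product: 5 (2Z)-3-iodo-4-[(4-methoxybenzyl)oxy]but-2-enal
Conditions: MnO2 (excess), CH2Cl2, rt; used at once
Reagents that add atoms: none
Why: Chemoselective allylic oxidation with MnO2 leaves the vinyl iodide, its geometry and the PMB ether untouched.

Step 4
Reactants: 5 (2Z)-3-iodo-4-[(4-methoxybenzyl)oxy]but-2-enal
Product: 6 1-({[(2Z)-2-iodopenta-2,4-dien-1-yl]oxy}methyl)-4-methoxybenzene
Conditions: Ph3PCH3Br, KHMDS, THF, 0 °C; then 5, −78 to 0 °C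
Reagents that add atoms: methyltriphenylphosphonium bromide, [Br-].C[P+](c1ccccc1)(c1ccccc1)c1ccccc1
Why: Wittig methylenation of the aldehyde gives the terminal diene; the C=C(I) geometry is not involved, so iodine stays cis to the new vinyl group.

Step 5
Reactants: 7 2-vinyloxirane (racemic)
Product: 8 (2R)-but-3-ene-1,2-diol
Conditions: (S,S)-(salen)Co(III)OAc (0.5 mol %), H2O (0.45 equiv), 0 °C to rt; unreacted (S)-epoxide distilled off
Reagents that add atoms: water, O
Why: Jacobsen hydrolytic kinetic resolution opens only the (R)-epoxide at its terminal carbon (usual sense for monosubstituted epoxides), so the stereocentre that becomes C5 of the target is obtained with retention.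

Step 6
Reactants: 8 (2R)-but-3-ene-1,2-diol
Product: 9 (4R)-2-(4-methoxyphenyl)-4-vinyl-1,3-dioxolane (both acetal epimers)
Conditions: 4-MeOC6H4CH(OMe)2, PPTS (cat.), CH2Cl2, rt
Reagents that add atoms: 4-methoxybenzaldehyde dimethyl acetal, COC(OC)c1ccc(OC)cc1
Why: Acid-catalysed transacetalisation to the p-methoxybenzylidene acetal; the stereocentre is not touched.

Step 7
Reactants: 9 (4R)-2-(4-methoxyphenyl)-4-vinyl-1,3-dioxolane
Product: 10 (2R)-2-[(4-methoxybenzyl)oxy]but-3-en-1-ol
Conditions: DIBAL-H, CH2Cl2, −78 to 0 °C; Rochelle salt work-up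
Reagents that add atoms: none
Why: Regioselective reductive acetal opening: aluminium binds the less hindered primary oxygen, so the PMB group stays on the secondary oxygen and the primary alcohol is freed.

Step 8
Reactants: 10 (2R)-2-[(4-methoxybenzyl)oxy]but-3-en-1-ol
Product: 11 (2R)-2-[(4-methoxybenzyl)oxy]but-3-enal
Conditions: Dess–Martin periodinane, CH2Cl2, 0 °C; used crude at once
Reagents that add atoms: none
Why: Dess–Martin oxidation is mild enough to give the α-alkoxy β,γ-unsaturated aldehyde without epimerisation or alkene migration if it is used immediately.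

Step 9
Reactants: 12 benzaldehyde
Product: 13 benzoic acid
Conditions: Oxone, DMF, rt
Reagents that add atoms: potassium peroxymonosulfate (Oxone), [K+].OOS(=O)(=O)[O-]
Why: Peroxymonosulfate oxidation of an aromatic aldehyde to the carboxylic acid.

Step 10
Reactants: 6 1-({[(2Z)-2-iodopenta-2,4-dien-1-yl]oxy}methyl)-4-methoxybenzene; 11 (2R)-2-[(4-methoxybenzyl)oxy]but-3-enal
Product: 17 triethyl{[(3R,4R,5Z)-3-[(4-methoxybenzyl)oxy]-5-{[(4-methoxybenzyl)oxy]methyl}octa-1,5,7-trien-4-yl]oxy}silane, via alkenyllithium 14 (not isolated), via alkenylmagnesium bromide 15 (not isolated), via bromomagnesium alkoxide 16 (not isolated)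
Conditions: 6, t-BuLi (2.0 equiv), Et2O, −78 °C; MgBr2·OEt2; then 11 premixed with MgBr2·OEt2 in CH2Cl2, −78 °C; then TESOTf, 2,6-lutidine, −78 to 0 °C
Reagents that add atoms: triethylsilyl trifluoromethanesulfonate, CC[Si](CC)(CC)OS(=O)(=O)C(F)(F)F
Why: Iodine–lithium exchange with retention, transmetalation to magnesium and Cram-chelate addition: magnesium bridges C=O and the α-OPMB oxygen and the alkenyl group attacks anti to the vinyl substituent, giving the 3,4-syn (4R) carbinol (C6 of the target), which is trapped in situ as its TES ether.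

Step 11
Reactants: 17 triethyl{[(3R,4R,5Z)-3-[(4-methoxybenzyl)oxy]-5-{[(4-methoxybenzyl)oxy]methyl}octa-1,5,7-trien-4-yl]oxy}silane
Product: 18 (3R,4R,5Z)-5-(hydroxymethyl)-4-[(triethylsilyl)oxy]octa-1,5,7-trien-3-ol
Conditions: DDQ (2.5 equiv), CH2Cl2/pH 7 buffer (10:1), 0 °C
Reagents that add atoms: none
Why: Oxidative cleavage of both PMB ethers by DDQ; under buffered conditions the TES ether and the alkenes survive (the diene carries a cis substituent at its terminus and is a poor Diels–Alder partner for DDQ).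

Step 12
Reactants: 18 (3R,4R,5Z)-5-(hydroxymethyl)-4-[(triethylsilyl)oxy]octa-1,5,7-trien-3-ol; 13 benzoic acid (2.5 equiv)
Product: 19 (3R,4R,5Z)-5-[(benzoyloxy)methyl]-4-[(triethylsilyl)oxy]octa-1,5,7-trien-3-yl benzoate
Conditions: DCC, DMAP (cat.), CH2Cl2, 0 °C to rt
Reagents that add atoms: none
Why: Steglich esterification acylates the primary and the secondary allylic hydroxyl with retention, while the third oxygen is blocked as the TES ether, so the benzoate positions are fixed.

Step 13
Reactants: 19 (3R,4R,5Z)-5-[(benzoyloxy)methyl]-4-[(triethylsilyl)oxy]octa-1,5,7-trien-3-yl benzoate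
Product: 20 [(5R,6R)-5-(benzoyloxy)-6-[(triethylsilyl)oxy]cyclohexa-1,3-dien-1-yl]methyl benzoate
Conditions: Grubbs II (5 mol %), CH2Cl2 (5 mM), 40 °C
Reagents that add atoms: none
Why: Ring-closing metathesis between the vinyl group and the terminal alkene of the diene closes the six-membered ring with loss of ethene; the Z-trisubstituted alkene becomes the second ring double bond and the stereocentres are not touched.

Step 14
Reactants: 20 [(5R,6R)-5-(benzoyloxy)-6-[(triethylsilyl)oxy]cyclohexa-1,3-dien-1-yl]methyl benzoate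
Product: 21 [(5R,6R)-5-(benzoyloxy)-6-hydroxycyclohexa-1,3-dien-1-yl]methyl benzoate
Conditions: HF·pyridine, pyridine, THF, 0 °C
Reagents that add atoms: none
Why: Buffered fluoride desilylation removes the TES ether under weakly acidic conditions that avoid base-induced benzoyl migration.

**Compound list**

1 | but-2-yne-1,4-diol | OCC#CCO | starting material
2 | 4-[(4-methoxybenzyl)oxy]but-2-yn-1-ol | OCC#CCOCc1ccc(OC)cc1 | intermediate
3 | sodium 2,2-bis(2-methoxyethoxy)-3-{[(4-methoxybenzyl)oxy]methyl}-2,5-dihydro-1,2-oxaaluminol-2-uide (cyclic alkenylalanate; in situ) | [Na+].COCCO[Al-]1(OCCOC)OCC=C1COCc1ccc(OC)cc1 | intermediate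
4 | (2Z)-3-iodo-4-[(4-methoxybenzyl)oxy]but-2-en-1-ol | OC/C=C(\I)COCc1ccc(OC)cc1 | intermediate
5 | (2Z)-3-iodo-4-[(4-methoxybenzyl)oxy]but-2-enal | O=C/C=C(\I)COCc1ccc(OC)cc1 | intermediate
6 | 1-({[(2Z)-2-iodopenta-2,4-dien-1-yl]oxy}methyl)-4-methoxybenzene | C=C/C=C(\I)COCc1ccc(OC)cc1 | intermediate
7 | 2-vinyloxirane (racemic) | C=CC1CO1 | starting material
8 | (2R)-but-3-ene-1,2-diol | C=C[C@@H](O)CO | intermediate
9 | (4R)-2-(4-methoxyphenyl)-4-vinyl-1,3-dioxolane (both acetal epimers) | C=C[C@@H]1COC(c2ccc(OC)cc2)O1 | intermediate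
10 | (2R)-2-[(4-methoxybenzyl)oxy]but-3-en-1-ol | C=C[C@@H](OCc1ccc(OC)cc1)CO | intermediate
11 | (2R)-2-[(4-methoxybenzyl)oxy]but-3-enal | C=C[C@@H](OCc1ccc(OC)cc1)C=O | intermediate
12 | benzaldehyde | O=Cc1ccccc1 | starting material
13 | benzoic acid | OC(=O)c1ccccc1 | intermediate
14 | {(2E)-1-[(4-methoxybenzyl)oxy]penta-2,4-dien-2-yl}lithium (Li cis to vinyl; in situ) | C=C/C=C(\[Li])COCc1ccc(OC)cc1 | intermediate
15 | bromo{(2Z)-1-[(4-methoxybenzyl)oxy]penta-2,4-dien-2-yl}magnesium (in situ) | C=C/C=C(\[Mg]Br)COCc1ccc(OC)cc1 | intermediate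
16 | bromomagnesium (3R,4R,5Z)-3-[(4-methoxybenzyl)oxy]-5-{[(4-methoxybenzyl)oxy]methyl}octa-1,5,7-trien-4-olate (in situ) | C=C[C@@H](OCc1ccc(OC)cc1)[C@H](O[Mg]Br)/C(COCc1ccc(OC)cc1)=C\C=C | intermediate
17 | triethyl{[(3R,4R,5Z)-3-[(4-methoxybenzyl)oxy]-5-{[(4-methoxybenzyl)oxy]methyl}octa-1,5,7-trien-4-yl]oxy}silane | C=C[C@@H](OCc1ccc(OC)cc1)[C@H](O[Si](CC)(CC)CC)/C(COCc1ccc(OC)cc1)=C\C=C | intermediate
18 | (3R,4R,5Z)-5-(hydroxymethyl)-4-[(triethylsilyl)oxy]octa-1,5,7-trien-3-ol | C=C[C@@H](O)[C@H](O[Si](CC)(CC)CC)/C(CO)=C\C=C | intermediate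
19 | (3R,4R,5Z)-5-[(benzoyloxy)methyl]-4-[(triethylsilyl)oxy]octa-1,5,7-trien-3-yl benzoate | C=C[C@@H](OC(=O)c1ccccc1)[C@H](O[Si](CC)(CC)CC)/C(COC(=O)c1ccccc1)=C\C=C | intermediate
20 | [(5R,6R)-5-(benzoyloxy)-6-[(triethylsilyl)oxy]cyclohexa-1,3-dien-1-yl]methyl benzoate | O=C(OCC1=CC=C[C@@H](OC(=O)c2ccccc2)[C@@H]1O[Si](CC)(CC)CC)c1ccccc1 | intermediate
21 | [(5R,6R)-5-(benzoyloxy)-6-hydroxycyclohexa-1,3-dien-1-yl]methyl benzoate (trans-5,6) | O=C(OCC1=CC=C[C@@H](OC(=O)c2ccccc2)[C@@H]1O)c1ccccc1 | target

**Totals**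
Total step count: 14.
Longest linear sequence: 9 steps (steps 1–4 then 10–14; the branch 5–8 then 10–14 is equally long; step 9 is a separate one-step branch).

**Steps most likely to fail**

Step 10 (chelation-controlled coupling with in situ silylation). The risks are low syn/anti selectivity, epimerisation of aldehyde 11, and β-elimination of the alkenylmetal. The fallback sets out from 6 and 11 and returns at 17. Alkenyllithium 14 is generated from 6 as before and added to 11 in THF without magnesium bromide, which gives the carbinol with little or Felkin (anti) control, mainly (3R,4S,5Z)-3-[(4-methoxybenzyl)oxy]-5-{[(4-methoxybenzyl)oxy]methyl}octa-1,5,7-trien-4-ol F1. Dess–Martin oxidation of the carbinol mixture gives the cross-conjugated ketone (3R,5Z)-3-[(4-methoxybenzyl)oxy]-5-{[(4-methoxybenzyl)oxy]methyl}octa-1,5,7-trien-4-one F2. C6 is then set by reagent-controlled 1,2-reduction instead of by C–C bond formation: (R)-Me-CBS with catecholborane at −78 °C (alkenyl as the large group, reinforced by the non-chelation Felkin bias of the α-alkoxy centre) gives the syn carbinol (3R,4R,5Z)-3-[(4-methoxybenzyl)oxy]-5-{[(4-methoxybenzyl)oxy]methyl}octa-1,5,7-trien-4-ol F3. Silylation of that with TESOTf and 2,6-lutidine gives 17.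

Step 13 (ring-closing metathesis of the triene dibenzoate). The risks are slow initiation next to the allylic benzoate, oligomerisation, and loss of the diene. The fallback sets out from 18 and returns at 20. The ring is closed before the ester coupling: diol 18, whose free allylic hydroxyl next to the vinyl group accelerates carbene formation, is cyclised with Hoveyda–Grubbs II in dilute CH2Cl2 to (1R,6R)-5-(hydroxymethyl)-6-[(triethylsilyl)oxy]cyclohexa-2,4-dien-1-ol F4. The two benzoic acid units 13 are then attached with DCC and DMAP to give 20.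

Step 14 (final desilylation on the cyclohexadiene). The risks are benzoyl migration to the freed hydroxyl and aromatisation by loss of benzoic acid. The fallback sets out from 19 and returns at 21. The TES group is removed on the acyclic triene 19 (HF·pyridine, THF), where aromatisation is impossible, to give (3R,4R,5Z)-5-[(benzoyloxy)methyl]-4-hydroxyocta-1,5,7-trien-3-yl benzoate F5. Ring-closing metathesis of that alcohol (Grubbs II, CH2Cl2, 40 °C) then delivers 21 directly under neutral conditions as the last step.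

**Further compounds**

F1 | step 10 | (3R,4S,5Z)-3-[(4-methoxybenzyl)oxy]-5-{[(4-methoxybenzyl)oxy]methyl}octa-1,5,7-trien-4-ol | C=C[C@@H](OCc1ccc(OC)cc1)[C@@H](O)/C(COCc1ccc(OC)cc1)=C\C=C
F2 | step 10 | (3R,5Z)-3-[(4-methoxybenzyl)oxy]-5-{[(4-methoxybenzyl)oxy]methyl}octa-1,5,7-trien-4-one | C=C[C@@H](OCc1ccc(OC)cc1)C(=O)/C(COCc1ccc(OC)cc1)=C\C=C
F3 | step 10 | (3R,4R,5Z)-3-[(4-methoxybenzyl)oxy]-5-{[(4-methoxybenzyl)oxy]methyl}octa-1,5,7-trien-4-ol | C=C[C@@H](OCc1ccc(OC)cc1)[C@H](O)/C(COCc1ccc(OC)cc1)=C\C=C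
F4 | step 13 | (1R,6R)-5-(hydroxymethyl)-6-[(triethylsilyl)oxy]cyclohexa-2,4-dien-1-ol | OCC1=CC=C[C@@H](O)[C@@H]1O[Si](CC)(CC)CC
F5 | step 14 | (3R,4R,5Z)-5-[(benzoyloxy)methyl]-4-hydroxyocta-1,5,7-trien-3-yl benzoate | C=C[C@@H](OC(=O)c1ccccc1)[C@H](O)/C(COC(=O)c1ccccc1)=C\C=C
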